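**Strategy**

Everything rests on disconnecting the C2'–C3' ring bond of the cyclohexane (C1' = CH2 on flavone C6, C2' = ring CH, C3' = C(OH)CH3, C7' = CMe2). Read with C1' as CHO, the trans C3'–OH/C2'–C1' pair is an anti β-hydroxy aldehyde, so one L-proline enamine aldol of acyclic 3,3-dimethyl-7-oxooctanal closes the carbocycle and sets both stereocentres. The aldehyde carbon then becomes C1' by addition of a phloroglucinol-derived aryllithium; the benzylic oxygen is excised through a para-quinone methide, and rings A/C of the flavone are completed by carbonylative alkyne annulation on the unmasked phenol, followed by hydrogenolysis.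

Key step: step 4

Assumption: both ring stereocentres of the target are S with OH trans to the C1' substituent, and L-proline is taken as the catalyst enantiomer because the acid-bridged enamine transition state that gives (2S,3S) anti aldols from aldehyde donors maps onto the (1S,2S) ring aldehyde.

**Route**

Step 1
Reactants: 1 2-(3-chloropropyl)-2-methyl-1,3-dioxolane; 2 diethyl isopropylidenemalonate
Product: 4 diethyl 2-[2-methyl-5-(2-methyl-1,3-dioxolan-2-yl)pentan-2-yl]propanedioate, via Grignard reagent 3 (not isolated)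
Conditions: Mg, cat. I2, THF, reflux; then CuI (10 mol %), 2, THF, −20 → 0 °C; aq. NH4Cl
Reagents that add atoms: none
Why: Copper-catalysed conjugate (1,4-) addition of a primary alkyl Grignard reagent to a doubly activated alkylidene malonate is an established way to create a quaternary carbon, and the dioxolane is inert to the organomagnesium.

Step 2
Reactants: 4 diethyl 2-[2-methyl-5-(2-methyl-1,3-dioxolan-2-yl)pentan-2-yl]propanedioate
Product: 5 ethyl 3,3-dimethyl-6-(2-methyl-1,3-dioxolan-2-yl)hexanoate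
Conditions: LiCl, H2O, DMSO, 160 °C
Reagents that add atoms: none
Why: Krapcho dealkoxycarbonylation (chloride attack on an ethyl group, loss of CO2, protonation) removes one ester under near-neutral conditions that a dioxolane tolerates.

Step 3
Reactants: 5 ethyl 3,3-dimethyl-6-(2-methyl-1,3-dioxolan-2-yl)hexanoate
Product: 7 3,3-dimethyl-7-oxooctanal, via ketal aldehyde 6 (not isolated)
Conditions: DIBAL-H (1.1 equiv), CH2Cl2, −78 °C; then 1 M HCl, THF, 0 °C → rt
Reagents that add atoms: water, O
Why: DIBAL-H partial reduction of the ester stops at the tetrahedral aluminium hemiacetal at −78 °C, which gives the aldehyde on acidic work-up, and the same dilute aqueous acid hydrolyses the dioxolane (acetal hydrolysis) to the methyl ketone.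

Step 4
Reactants: 7 3,3-dimethyl-7-oxooctanal
Product: 8 (1S,2S)-2-hydroxy-2,6,6-trimethylcyclohexane-1-carbaldehyde
Conditions: L-proline (20 mol %), DMSO, rt
Reagents that add atoms: none
Why: Proline condenses with the aldehyde of 7 (the faster amine acceptor) to an E-enamine whose nucleophilic carbon (C2 of 7, future C2') adds to the C7 ketone held by a hydrogen bond to the carboxylic acid, and hydrolysis of the iminium then releases 8 and the catalyst. The closest known reaction type is the proline-catalysed intramolecular enolexo aldolisation of dialdehydes and keto-aldehydes. The single new ring closes in the 6-(enolexo)-exo-trig mode through formation of the C2'–C3' bond only. C2' is set by attack from the enamine face on the side of the carboxylic acid, and C3' by the ketone face exposed when the ring tether lies pseudo-equatorial (anti to the enamine C=C) and the methyl group gauche in the chair-like acid-bridged transition state, which is the arrangement that gives (2S,3S) anti aldols from L-proline and here places OH trans to CHO with both centres S. The step needs donor/acceptor chemoselectivity, anti diastereoselectivity and one enantioface: the aldehyde has a single enolisable CH2 and forms its enamine far faster than the methyl ketone, its own carbonyl is a poorer acceptor next to the β-quaternary carbon, the gem-dimethyl group favours ring closure (gem-dialkyl effect), and the product aldehyde, flanked by two fully substituted carbons, should not re-enter the enamine cycle and epimerise.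

Step 5
Reactants: 8 (1S,2S)-2-hydroxy-2,6,6-trimethylcyclohexane-1-carbaldehyde
Product: 9 (1S,2S)-2,6,6-trimethyl-2-[(triethylsilyl)oxy]cyclohexane-1-carbaldehyde
Conditions: TESOTf, 2,6-lutidine, CH2Cl2, −78 → −40 °C
Reagents that add atoms: triethylsilyl trifluoromethanesulfonate, CC[Si](CC)(CC)OS(=O)(=O)C(F)(F)F
Why: Silylation of the hindered tertiary alcohol with a silyl triflate and 2,6-lutidine at low temperature (O-silylation) blocks retro-aldol cleavage and dehydration of freshly prepared 8 and leaves both stereocentres untouched.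

Step 6
Reactants: 10 3,5-bis(benzyloxy)phenol
Product: 11 [3,5-bis(benzyloxy)phenoxy]tri(propan-2-yl)silane
Conditions: TIPSCl, imidazole, DMF, rt
Reagents that add atoms: chlorotri(propan-2-yl)silane, CC(C)[Si](Cl)(C(C)C)C(C)C
Why: Standard O-silylation of a phenol gives a bulky triisopropylsilyl ether that survives organolithium reagents, shields its own ortho positions and later serves as the fluoride-cleavable trigger para to the new benzylic carbon.

Step 7
Reactants: 11 [3,5-bis(benzyloxy)phenoxy]tri(propan-2-yl)silane; 9 (1S,2S)-2,6,6-trimethyl-2-[(triethylsilyl)oxy]cyclohexane-1-carbaldehyde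
Product: 14 {2,6-bis(benzyloxy)-4-[(triisopropylsilyl)oxy]phenyl}{(1R,2S)-2,6,6-trimethyl-2-[(triethylsilyl)oxy]cyclohexyl}methyl acetate (both carbinol epimers; ring geometry as in 9), via aryllithium 12 (not isolated), via lithium alkoxide 13 (not isolated)
Conditions: 11, n-BuLi, TMEDA, THF, 0 °C; then 9, −78 → −40 °C; then Ac2O, −40 → 0 °C
Reagents that add atoms: acetic anhydride, CC(=O)OC(C)=O
Why: Directed ortho-lithiation takes place at the ring position flanked and coordinated by both benzyloxy groups (the most acidic C–H, favoured over benzylic metalation at 0 °C with TMEDA), the aryllithium then adds 1,2 to the aldehyde faster than it can remove the shielded α-hydrogen, and acetic anhydride traps the lithium alkoxide as the acetate; the new carbinol centre forms as an epimer mixture, which is irrelevant because step 8 removes it.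

Step 8
Reactants: 14 {2,6-bis(benzyloxy)-4-[(triisopropylsilyl)oxy]phenyl}{(1R,2S)-2,6,6-trimethyl-2-[(triethylsilyl)oxy]cyclohexyl}methyl acetate
Product: 17 3,5-bis(benzyloxy)-4-{[(1S,2S)-2-hydroxy-2,6,6-trimethylcyclohexyl]methyl}phenol, via quinone methide 15 (not isolated), via triethylsilyl ether 16 (not isolated)
Conditions: NaBH4 (5 equiv), TBAF (1.1 equiv), THF–EtOH (9:1), 0 °C; then TBAF (4 equiv), 50 °C
Reagents that add atoms: none
Why: Fluoride cleaves the aryl silyl ether first, the phenoxide expels the para-benzylic acetate (1,6-elimination) to a para-quinone methide that borohydride reduces by 1,6-hydride addition without touching C2', and excess fluoride at 50 °C then removes the more hindered tertiary triethylsilyl ether (quinone-methide-mediated reductive deoxygenation followed by desilylation).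

Step 9
Reactants: 17 3,5-bis(benzyloxy)-4-{[(1S,2S)-2-hydroxy-2,6,6-trimethylcyclohexyl]methyl}phenol
Product: 18 3,5-bis(benzyloxy)-4-{[(1S,2S)-2-hydroxy-2,6,6-trimethylcyclohexyl]methyl}-2-iodophenol
Conditions: NIS (1.0 equiv), CH2Cl2, −20 → 0 °C, dark
Reagents that add atoms: N-iodosuccinimide, O=C1CCC(=O)N1I
Why: Electrophilic aromatic iodination of the electron-rich phenol can only occur at the two symmetry-equivalent positions ortho to OH because the para position carries the side chain, so one equivalent of NIS at low temperature should give a single mono-iodide.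

Step 10
Reactants: 19 3,4-bis(benzyloxy)benzaldehyde
Product: 20 1,2-bis(benzyloxy)-4-ethynylbenzene
Conditions: dimethyl (1-diazo-2-oxopropyl)phosphonate, K2CO3, MeOH–THF, rt
Reagents that add atoms: dimethyl (1-diazo-2-oxopropyl)phosphonate, CC(=O)C(=[N+]=[N-])P(=O)(OC)OC
Why: Seyferth–Gilbert homologation with the Ohira–Bestmann reagent converts the non-enolisable aryl aldehyde directly into the terminal alkyne under mild carbonate conditions that benzyl ethers tolerate.

Step 11
Reactants: 18 3,5-bis(benzyloxy)-4-{[(1S,2S)-2-hydroxy-2,6,6-trimethylcyclohexyl]methyl}-2-iodophenol; 20 1,2-bis(benzyloxy)-4-ethynylbenzene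
Product: 22 5,7-bis(benzyloxy)-2-[3,4-bis(benzyloxy)phenyl]-6-{[(1S,2S)-2-hydroxy-2,6,6-trimethylcyclohexyl]methyl}-4H-chromen-4-one, via ynone 21 (not isolated)
Conditions: PdCl2(PPh3)2 (5 mol %), dppp, thiourea, Et2NH, DBU, DMF, CO (1 atm), 40 °C
Reagents that add atoms: carbon monoxide, [C-]#[O+]
Why: Palladium-catalysed carbonylative Sonogashira coupling (oxidative addition, CO insertion, alkynylation) gives the o-hydroxyaryl ynone, which the secondary amine converts through conjugate addition into the 6-endo ring closure that forms the chromone, and because the phenol oxygen para to the side chain becomes O1 the 6-substituted (not 8-substituted) flavone is the only possible regioisomer.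

Step 12
Reactants: 22 5,7-bis(benzyloxy)-2-[3,4-bis(benzyloxy)phenyl]-6-{[(1S,2S)-2-hydroxy-2,6,6-trimethylcyclohexyl]methyl}-4H-chromen-4-one
Product: 23 2-(3,4-dihydroxyphenyl)-5,7-dihydroxy-6-{[(1S,2S)-2-hydroxy-2,6,6-trimethylcyclohexyl]methyl}-4H-chromen-4-one (CNP0257603.1)
Conditions: H2 (1 atm), 10 % Pd/C, THF–MeOH, rt
Reagents that add atoms: none
Why: Catalytic hydrogenolysis cleaves the four benzyl aryl ethers under neutral conditions that spare the acid-sensitive tertiary alcohol and, at one atmosphere and room temperature with monitoring, the chromone C2=C3 bond.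

**Compound list**

1 | 2-(3-chloropropyl)-2-methyl-1,3-dioxolane | CC1(CCCCl)OCCO1 | starting material
2 | diethyl isopropylidenemalonate | CCOC(=O)C(=C(C)C)C(=O)OCC | starting material
3 | [3-(2-methyl-1,3-dioxolan-2-yl)propyl]magnesium chloride (not isolated) | CC1(CCC[Mg]Cl)OCCO1 | intermediate
4 | diethyl 2-[2-methyl-5-(2-methyl-1,3-dioxolan-2-yl)pentan-2-yl]propanedioate | CCOC(=O)C(C(=O)OCC)C(C)(C)CCCC1(C)OCCO1 | intermediate
5 | ethyl 3,3-dimethyl-6-(2-methyl-1,3-dioxolan-2-yl)hexanoate | CCOC(=O)CC(C)(C)CCCC1(C)OCCO1 | intermediate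
6 | 3,3-dimethyl-6-(2-methyl-1,3-dioxolan-2-yl)hexanal (not isolated) | CC1(CCCC(C)(C)CC=O)OCCO1 | intermediate
7 | 3,3-dimethyl-7-oxooctanal | CC(=O)CCCC(C)(C)CC=O | intermediate
8 | (1S,2S)-2-hydroxy-2,6,6-trimethylcyclohexane-1-carbaldehyde | CC1(C)CCC[C@](C)(O)[C@H]1C=O | intermediate
9 | (1S,2S)-2,6,6-trimethyl-2-[(triethylsilyl)oxy]cyclohexane-1-carbaldehyde | CC1(C)CCC[C@](C)(O[Si](CC)(CC)CC)[C@H]1C=O | intermediate
10 | 3,5-bis(benzyloxy)phenol | Oc1cc(OCc2ccccc2)cc(OCc2ccccc2)c1 | starting material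
11 | [3,5-bis(benzyloxy)phenoxy]tri(propan-2-yl)silane | CC(C)[Si](Oc1cc(OCc2ccccc2)cc(OCc2ccccc2)c1)(C(C)C)C(C)C | intermediate
12 | {2,6-bis(benzyloxy)-4-[(triisopropylsilyl)oxy]phenyl}lithium (not isolated) | [Li]c1c(OCc2ccccc2)cc(O[Si](C(C)C)(C(C)C)C(C)C)cc1OCc1ccccc1 | intermediate
13 | lithium {2,6-bis(benzyloxy)-4-[(triisopropylsilyl)oxy]phenyl}{(1R,2S)-2,6,6-trimethyl-2-[(triethylsilyl)oxy]cyclohexyl}methanolate (both carbinol epimers; not isolated) | CC1(C)CCC[C@](C)(O[Si](CC)(CC)CC)[C@H]1C(O[Li])c1c(OCc2ccccc2)cc(O[Si](C(C)C)(C(C)C)C(C)C)cc1OCc1ccccc1 | intermediate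
14 | {2,6-bis(benzyloxy)-4-[(triisopropylsilyl)oxy]phenyl}{(1R,2S)-2,6,6-trimethyl-2-[(triethylsilyl)oxy]cyclohexyl}methyl acetate (both carbinol epimers) | CC1(C)CCC[C@](C)(O[Si](CC)(CC)CC)[C@H]1C(OC(C)=O)c1c(OCc2ccccc2)cc(O[Si](C(C)C)(C(C)C)C(C)C)cc1OCc1ccccc1 | intermediate
15 | 3,5-bis(benzyloxy)-4-({(1S,2S)-2,6,6-trimethyl-2-[(triethylsilyl)oxy]cyclohexyl}methylidene)cyclohexa-2,5-dien-1-one (not isolated) | CC1(C)CCC[C@](C)(O[Si](CC)(CC)CC)[C@H]1C=C1C(OCc2ccccc2)=CC(=O)C=C1OCc1ccccc1 | intermediate
16 | 3,5-bis(benzyloxy)-4-({(1S,2S)-2,6,6-trimethyl-2-[(triethylsilyl)oxy]cyclohexyl}methyl)phenol (not isolated) | CC1(C)CCC[C@](C)(O[Si](CC)(CC)CC)[C@H]1Cc1c(OCc2ccccc2)cc(O)cc1OCc1ccccc1 | intermediate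
17 | 3,5-bis(benzyloxy)-4-{[(1S,2S)-2-hydroxy-2,6,6-trimethylcyclohexyl]methyl}phenol | CC1(C)CCC[C@](C)(O)[C@H]1Cc1c(OCc2ccccc2)cc(O)cc1OCc1ccccc1 | intermediate
18 | 3,5-bis(benzyloxy)-4-{[(1S,2S)-2-hydroxy-2,6,6-trimethylcyclohexyl]methyl}-2-iodophenol | CC1(C)CCC[C@](C)(O)[C@H]1Cc1c(OCc2ccccc2)cc(O)c(I)c1OCc1ccccc1 | intermediate
19 | 3,4-bis(benzyloxy)benzaldehyde | O=Cc1ccc(OCc2ccccc2)c(OCc2ccccc2)c1 | starting material
20 | 1,2-bis(benzyloxy)-4-ethynylbenzene | C#Cc1ccc(OCc2ccccc2)c(OCc2ccccc2)c1 | intermediate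
21 | 1-(2,4-bis(benzyloxy)-6-hydroxy-3-{[(1S,2S)-2-hydroxy-2,6,6-trimethylcyclohexyl]methyl}phenyl)-3-[3,4-bis(benzyloxy)phenyl]prop-2-yn-1-one (not isolated) | CC1(C)CCC[C@](C)(O)[C@H]1Cc1c(OCc2ccccc2)cc(O)c(C(=O)C#Cc2ccc(OCc3ccccc3)c(OCc3ccccc3)c2)c1OCc1ccccc1 | intermediate
22 | 5,7-bis(benzyloxy)-2-[3,4-bis(benzyloxy)phenyl]-6-{[(1S,2S)-2-hydroxy-2,6,6-trimethylcyclohexyl]methyl}-4H-chromen-4-one | CC1(C)CCC[C@](C)(O)[C@H]1Cc1c(OCc2ccccc2)cc2oc(-c3ccc(OCc4ccccc4)c(OCc4ccccc4)c3)cc(=O)c2c1OCc1ccccc1 | intermediate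
23 | 2-(3,4-dihydroxyphenyl)-5,7-dihydroxy-6-{[(1S,2S)-2-hydroxy-2,6,6-trimethylcyclohexyl]methyl}-4H-chromen-4-one | CC1(C)CCC[C@](C)(O)[C@H]1Cc1c(O)cc2oc(-c3ccc(O)c(O)c3)cc(=O)c2c1O | target

**Step count**

Total steps: 12. Longest linear sequence: 10 (steps 1, 2, 3, 4, 5, 7, 8, 9, 11, 12).

**Steps most likely to fail**

1. Step 4. The cyclisation may be slow or misdirected: the neopentyl-type enamine must add to a methyl ketone, and in the chair transition state the ketone methyl is pushed syn-axial to one C7' methyl. Closure may therefore stall, lose facial or anti selectivity, divert to the isomeric ring formed when the C6 ketone enamine attacks the aldehyde, or be followed by dehydration to the conjugated enal. The fallback sets out from 7 and returns at 8. Compound 7 is cyclised with pyrrolidinium acetate (a less encumbered, achiral enamine catalyst) and the crude aldol is reduced in the same flask with NaBH4 to racemic trans-2-(hydroxymethyl)-1,3,3-trimethylcyclohexan-1-ol F1, which is freed from any cis isomer by chromatography. The primary hydroxyl is esterified with (S)-2-methoxy-2-phenylacetic acid (DCC, DMAP) to give the diastereomeric esters [(1R,2S)-2-hydroxy-2,6,6-trimethylcyclohexyl]methyl (2S)-2-methoxy-2-phenylacetate F2 and [(1S,2R)-2-hydroxy-2,6,6-trimethylcyclohexyl]methyl (2S)-2-methoxy-2-phenylacetate F3, which are separated by chromatography or crystallisation. Saponification of F2 (LiOH, THF–H2O) gives (1S,2R)-2-(hydroxymethyl)-1,3,3-trimethylcyclohexan-1-ol F4, and oxidation of the primary alcohol only (TEMPO, PhI(OAc)2, CH2Cl2) regains 8.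

2. Step 7. Proton transfer may win over C–C bond formation: the 2,6-disubstituted aryllithium may deprotonate the aldehyde, which is flanked by two fully substituted carbons, leading to epimerisation at C2' or β-elimination of silanolate instead of addition. The fallback sets out from 9 and returns at 17, replacing carbonyl addition by sp3–sp2 cross-coupling and bypassing step 8 as well. Compound 9 is reduced (DIBAL-H, CH2Cl2, −78 °C) to [(1R,2S)-2,6,6-trimethyl-2-(triethylsilyloxy)cyclohexyl]methanol F5 and converted (I2, PPh3, imidazole) into triethyl{[(1S,2S)-2-(iodomethyl)-1,3,3-trimethylcyclohexyl]oxy}silane F6. Zinc insertion (Zn dust, LiCl, THF, 40 °C) gives {[(1S,2S)-2,6,6-trimethyl-2-(triethylsilyloxy)cyclohexyl]methyl}zinc iodide F7. Negishi coupling (Pd(OAc)2, SPhos, THF–NMP, 60 °C) with [3,5-bis(benzyloxy)-4-iodophenoxy]tri(propan-2-yl)silane F8, obtained by quenching 12 with iodine, gives {3,5-bis(benzyloxy)-4-({(1S,2S)-2,6,6-trimethyl-2-[(triethylsilyl)oxy]cyclohexyl}methyl)phenoxy}tri(propan-2-yl)silane F9, which already lacks the benzylic oxygen. Excess TBAF (THF, 50 °C) then gives 17.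

3. Step 11. Control may be lost in the palladium cascade: oxidative addition at the di-ortho-substituted, electron-rich iodide may be slow, direct non-carbonylative alkynylation may lead to a benzofuran, or the ynone may close 5-exo to an aurone instead of 6-endo to the flavone. The fallback sets out from 18 and returns at 22, building ring C stepwise. Stille coupling of 18 with tributyl(1-ethoxyvinyl)stannane (PdCl2(PPh3)2, dioxane, 90 °C) gives 3,5-bis(benzyloxy)-2-(1-ethoxyethenyl)-4-{[(1S,2S)-2-hydroxy-2,6,6-trimethylcyclohexyl]methyl}phenol F10. Brief hydrolysis on work-up (1 M HCl, THF, rt) gives 1-(2,4-bis(benzyloxy)-6-hydroxy-3-{[(1S,2S)-2-hydroxy-2,6,6-trimethylcyclohexyl]methyl}phenyl)ethan-1-one F11. Claisen–Schmidt condensation with 19 (KOH, EtOH, rt) gives (E)-1-(2,4-bis(benzyloxy)-6-hydroxy-3-{[(1S,2S)-2-hydroxy-2,6,6-trimethylcyclohexyl]methyl}phenyl)-3-[3,4-bis(benzyloxy)phenyl]prop-2-en-1-one F12. Oxidative cyclisation with catalytic I2 in DMSO (120 °C) delivers 22.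

**Further compounds**

F1 | step 4 | racemic trans-2-(hydroxymethyl)-1,3,3-trimethylcyclohexan-1-ol (one enantiomer drawn) | CC1(C)CCC[C@](C)(O)[C@H]1CO
F2 | step 4 | [(1R,2S)-2-hydroxy-2,6,6-trimethylcyclohexyl]methyl (2S)-2-methoxy-2-phenylacetate | CC1(C)CCC[C@](C)(O)[C@H]1COC(=O)[C@@H](OC)c1ccccc1
F3 | step 4 | [(1S,2R)-2-hydroxy-2,6,6-trimethylcyclohexyl]methyl (2S)-2-methoxy-2-phenylacetate | CC1(C)CCC[C@@](C)(O)[C@@H]1COC(=O)[C@@H](OC)c1ccccc1
F4 | step 4 | (1S,2R)-2-(hydroxymethyl)-1,3,3-trimethylcyclohexan-1-ol | CC1(C)CCC[C@](C)(O)[C@H]1CO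
F5 | step 7 | [(1R,2S)-2,6,6-trimethyl-2-(triethylsilyloxy)cyclohexyl]methanol | CC1(C)CCC[C@](C)(O[Si](CC)(CC)CC)[C@H]1CO
F6 | step 7 | triethyl{[(1S,2S)-2-(iodomethyl)-1,3,3-trimethylcyclohexyl]oxy}silane | CC1(C)CCC[C@](C)(O[Si](CC)(CC)CC)[C@H]1CI
F7 | step 7 | {[(1S,2S)-2,6,6-trimethyl-2-(triethylsilyloxy)cyclohexyl]methyl}zinc iodide | CC1(C)CCC[C@](C)(O[Si](CC)(CC)CC)[C@H]1C[Zn]I
F8 | step 7 | [3,5-bis(benzyloxy)-4-iodophenoxy]tri(propan-2-yl)silane | CC(C)[Si](Oc1cc(OCc2ccccc2)c(I)c(OCc2ccccc2)c1)(C(C)C)C(C)C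
F9 | step 7 | {3,5-bis(benzyloxy)-4-({(1S,2S)-2,6,6-trimethyl-2-[(triethylsilyl)oxy]cyclohexyl}methyl)phenoxy}tri(propan-2-yl)silane | CC1(C)CCC[C@](C)(O[Si](CC)(CC)CC)[C@H]1Cc1c(OCc2ccccc2)cc(O[Si](C(C)C)(C(C)C)C(C)C)cc1OCc1ccccc1
F10 | step 11 | 3,5-bis(benzyloxy)-2-(1-ethoxyethenyl)-4-{[(1S,2S)-2-hydroxy-2,6,6-trimethylcyclohexyl]methyl}phenol | CC1(C)CCC[C@](C)(O)[C@H]1Cc1c(OCc2ccccc2)cc(O)c(C(=C)OCC)c1OCc1ccccc1
F11 | step 11 | 1-(2,4-bis(benzyloxy)-6-hydroxy-3-{[(1S,2S)-2-hydroxy-2,6,6-trimethylcyclohexyl]methyl}phenyl)ethan-1-one | CC1(C)CCC[C@](C)(O)[C@H]1Cc1c(OCc2ccccc2)cc(O)c(C(C)=O)c1OCc1ccccc1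
F12 | step 11 | (E)-1-(2,4-bis(benzyloxy)-6-hydroxy-3-{[(1S,2S)-2-hydroxy-2,6,6-trimethylcyclohexyl]methyl}phenyl)-3-[3,4-bis(benzyloxy)phenyl]prop-2-en-1-one | CC1(C)CCC[C@](C)(O)[C@H]1Cc1c(OCc2ccccc2)cc(O)c(C(=O)/C=C/c2ccc(OCc3ccccc3)c(OCc3ccccc3)c2)c1OCc1ccccc1
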